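## Retrosynthetic overview

1. Target 16 ⇐ diol 14 by two esterifications (secondary C8–OH as propanoate first, tertiary C11–OH as acetate last).
2. 14 ⇐ lactol enone 12: the C1–C5 bond is made by an intramolecular Stetter addition (C5 formyl carbon as acyl anion onto the enone β-carbon C1), closing the seven-membered ring first; aldol condensation (C4=C5) then closes the cyclopentenone in the same flask.
3. 12 ⇐ lactone 9 by partial reduction and cross-metathesis with ethyl vinyl ketone (brings C2–C4 and C15).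
4. 9 ⇐ butenolide 7 + isopropanol: C7–C11 by conjugate addition of the acetone ketyl radical anti to the C8 side chain.
5. 7 ⇐ (S)-β-citronellene 1 (C10 from the chiral pool) via aldehyde 2, proline α-aminoxylation (sets C8), Z-Wittig and lactonisation.

Assumption: (S)-(−)-β-citronellene of high ee is taken as commercial; atoms are referred to by guaiane numbering (C1 ring-fusion CH, C2 CH2, C3 C=O, C4=C5 enone, C6 CH2, C7 CH bearing C11, C8 CH–O, C9 CH2, C10 CH–Me); lactols are drawn as one ring tautomer.

## Route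

Step 1
Reactants: 1 (S)-(−)-β-citronellene [(3S)-3,7-dimethylocta-1,6-diene]
Product: 2 (4S)-4-methylhex-5-enal
Conditions: O3 (1.0 equiv, Sudan Red 7B end-point), pyridine (cat.), CH2Cl2/MeOH, −78 °C; Me2S, −78 °C → rt
Reagents that add atoms: ozone, [O-][O+]=O
Why: Electrophilic ozone cleaves the electron-rich trisubstituted alkene much faster than the monosubstituted vinyl group (chemoselective ozonolysis, reductive work-up), and the methyl-bearing stereocentre (future C10) is not touched.

Step 2
Reactants: 2 (4S)-4-methylhex-5-enal; 3 methyl (triphenylphosphoranylidene)acetate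
Product: 5 methyl (2Z,4R,6S)-6-methyl-4-[(phenylamino)oxy]octa-2,7-dienoate, via aminoxy aldehyde 4 (not isolated)
Conditions: PhNO, L-proline (20 mol%), DMSO, rt, 30 min; then 3 (1.5 equiv), MeOH, 0 °C
Reagents that add atoms: nitrosobenzene, O=Nc1ccccc1
Why: Proline enamine catalysis (organocatalytic α-aminoxylation, O-selective nitroso aldol) delivers the oxygen to one enamine face under catalyst control to set C8 as R, and the stabilised ylide olefinates the α-oxygenated aldehyde Z-selectively in methanol (Wittig reaction) before it can racemise.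

Step 3
Reactants: 5 methyl (2Z,4R,6S)-6-methyl-4-[(phenylamino)oxy]octa-2,7-dienoate
Product: 7 (5R)-5-[(2S)-2-methylbut-3-en-1-yl]furan-2(5H)-one, via hydroxy ester 6 (not isolated)
Conditions: Cu(OAc)2·H2O (30 mol%), MeOH, rt; then p-TsOH (cat.), CH2Cl2, rt
Reagents that add atoms: none
Why: Copper(II) cleaves the weak N–O bond to free the γ-hydroxyl, which the Z-alkene holds next to the ester so that it lactonises (intramolecular transesterification) to the butenolide without change at C8.

Step 4
Reactants: 7 (5R)-5-[(2S)-2-methylbut-3-en-1-yl]furan-2(5H)-one; 8 propan-2-ol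
Product: 9 (4S,5R)-4-(2-hydroxypropan-2-yl)-5-[(2S)-2-methylbut-3-en-1-yl]dihydrofuran-2(3H)-one
Conditions: hν (350 nm), Ph2CO (20 mol%), 8 as solvent (0.05 M), Ar, rt
Reagents that add atoms: none
Why: Triplet benzophenone abstracts the carbinol hydrogen of isopropanol, and the nucleophilic 2-hydroxy-2-propyl (ketyl) radical, a polarity-reversed acetone carbonyl carbon, adds to the butenolide β-carbon anti to the C5 side chain (Giese-type radical conjugate addition), setting C7 as S (trans-4,5 lactone).

Step 5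
Reactants: 9 (4S,5R)-4-(2-hydroxypropan-2-yl)-5-[(2S)-2-methylbut-3-en-1-yl]dihydrofuran-2(3H)-one
Product: 10 (4S,5R)-4-(2-hydroxypropan-2-yl)-5-[(2S)-2-methylbut-3-en-1-yl]tetrahydrofuran-2-ol (anomer mixture)
Conditions: DIBAL-H (2.2 equiv), CH2Cl2, −78 °C; aq. Rochelle salt
Reagents that add atoms: none
Why: At −78 °C the aluminium hemiacetal of a γ-lactone is stable, so reduction stops at the lactol (partial lactone reduction); the isolated alkene and the existing stereocentres are unaffected.

Step 6
Reactants: 10 lactol (as above); 11 pent-1-en-3-one (ethyl vinyl ketone)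
Product: 12 (4E,6S)-7-[(2R,3S)-5-hydroxy-3-(2-hydroxypropan-2-yl)tetrahydrofuran-2-yl]-6-methylhept-4-en-3-one (anomer mixture)
Conditions: 11 (3 equiv), Hoveyda–Grubbs II (5 mol%), CH2Cl2, 40 °C
Reagents that add atoms: none
Why: Olefin cross-metathesis between a terminal alkene and an electron-poor vinyl ketone gives the E-enone selectively, and the ruthenium carbene tolerates the hemiacetal and the tertiary alcohol.

Step 7
Reactants: 12 (4E,6S)-7-[(2R,3S)-5-hydroxy-3-(2-hydroxypropan-2-yl)tetrahydrofuran-2-yl]-6-methylhept-4-en-3-one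
Product: 14 (5S,6R,8S,8aR)-6-hydroxy-5-(2-hydroxypropan-2-yl)-3,8-dimethyl-4,5,6,7,8,8a-hexahydroazulen-2(1H)-one, via diketone 13 (not isolated)
Conditions: 3-benzyl-5-(2-hydroxyethyl)-4-methylthiazolium chloride (20 mol%), Et3N (0.5 equiv), EtOH, 75 °C; then 2 M aq. KOH, 60 °C (one pot)
Reagents that add atoms: none
Why: Proposed new method: the lactol reacts through its open γ-hydroxy aldehyde tautomer, whose formyl carbon (C5) the thiazol-2-ylidene converts into a nucleophilic Breslow (acyl anion) intermediate that adds 7-exo-trig to the enone β-carbon C1 (intramolecular Stetter reaction; closest precedent is 5- and 6-membered intramolecular Stetter cyclisation and Stetter reactions of hemiacetal aldehydes such as sugars), the heavily substituted tether favouring closure, and hydroxide then equilibrates C1 (α to the new ketone) trans to the C10 methyl and drives aldol condensation of the ethyl ketone onto the ring ketone (Stetter-type cyclopentenone synthesis), fixing C1 as R.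

Step 8
Reactants: 14 diol (as above)
Product: 15 (5S,6R,8S,8aR)-5-(2-hydroxypropan-2-yl)-3,8-dimethyl-2-oxo-1,2,4,5,6,7,8,8a-octahydroazulen-6-yl propanoate
Conditions: (EtCO)2O (1.5 equiv), pyridine, DMAP (10 mol%), CH2Cl2, 0 °C → rt
Reagents that add atoms: propanoic anhydride, CCC(=O)OC(=O)CC
Why: DMAP-catalysed acylation is far faster at the secondary C8 hydroxyl than at the hindered tertiary one, so the propanoate goes on regioselectively with retention.

Step 9
Reactants: 15 (as above)
Product: 16 (5S,6R,8S,8aR)-5-(2-acetoxypropan-2-yl)-3,8-dimethyl-2-oxo-1,2,4,5,6,7,8,8a-octahydroazulen-6-yl propanoate (target)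
Conditions: Ac2O (3 equiv), Sc(OTf)3 (2 mol%), MeCN, −20 °C
Reagents that add atoms: acetic anhydride, CC(=O)OC(C)=O
Why: Scandium triflate activates the anhydride strongly enough to esterify the tertiary alcohol at low temperature (Lewis-acid-catalysed acylation) faster than it ionises, leaving the enone and the secondary ester untouched.

## Compound list

1 | (S)-(−)-β-citronellene, (3S)-3,7-dimethylocta-1,6-diene | C=C[C@@H](C)CCC=C(C)C | starting material
2 | (4S)-4-methylhex-5-enal | C=C[C@@H](C)CCC=O | intermediate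
3 | methyl (triphenylphosphoranylidene)acetate | COC(=O)C=P(c1ccccc1)(c1ccccc1)c1ccccc1 | starting material
4 | (2R,4S)-4-methyl-2-[(phenylamino)oxy]hex-5-enal | O=C[C@H](ONc1ccccc1)C[C@H](C)C=C | intermediate
5 | methyl (2Z,4R,6S)-6-methyl-4-[(phenylamino)oxy]octa-2,7-dienoate | COC(=O)/C=C\[C@H](ONc1ccccc1)C[C@H](C)C=C | intermediate
6 | methyl (2Z,4R,6S)-4-hydroxy-6-methylocta-2,7-dienoate | COC(=O)/C=C\[C@H](O)C[C@H](C)C=C | intermediate
7 | (5R)-5-[(2S)-2-methylbut-3-en-1-yl]furan-2(5H)-one | O=C1C=C[C@@H](C[C@H](C)C=C)O1 | intermediate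
8 | propan-2-ol | CC(C)O | starting material
9 | (4S,5R)-4-(2-hydroxypropan-2-yl)-5-[(2S)-2-methylbut-3-en-1-yl]dihydrofuran-2(3H)-one | O=C1C[C@H](C(C)(C)O)[C@@H](C[C@H](C)C=C)O1 | intermediate
10 | (4S,5R)-4-(2-hydroxypropan-2-yl)-5-[(2S)-2-methylbut-3-en-1-yl]tetrahydrofuran-2-ol | OC1C[C@H](C(C)(C)O)[C@@H](C[C@H](C)C=C)O1 | intermediate
11 | pent-1-en-3-one (ethyl vinyl ketone) | CCC(=O)C=C | starting material
12 | (4E,6S)-7-[(2R,3S)-5-hydroxy-3-(2-hydroxypropan-2-yl)tetrahydrofuran-2-yl]-6-methylhept-4-en-3-one | OC1C[C@H](C(C)(C)O)[C@@H](C[C@H](C)/C=C/C(=O)CC)O1 | intermediate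
13 | (2R,3S,5R,6S)-5-hydroxy-6-(2-hydroxypropan-2-yl)-3-methyl-2-(2-oxobutyl)cycloheptan-1-one | O=C1C[C@H](C(C)(C)O)[C@H](O)C[C@H](C)[C@H]1CC(=O)CC | intermediate
14 | (5S,6R,8S,8aR)-6-hydroxy-5-(2-hydroxypropan-2-yl)-3,8-dimethyl-4,5,6,7,8,8a-hexahydroazulen-2(1H)-one | O[C@@H]1C[C@H](C)[C@H]2CC(=O)C(C)=C2C[C@@H]1C(C)(C)O | intermediate
15 | (5S,6R,8S,8aR)-5-(2-hydroxypropan-2-yl)-3,8-dimethyl-2-oxo-1,2,4,5,6,7,8,8a-octahydroazulen-6-yl propanoate | CCC(=O)O[C@@H]1C[C@H](C)[C@H]2CC(=O)C(C)=C2C[C@@H]1C(C)(C)O | intermediate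
16 | (5S,6R,8S,8aR)-5-(2-acetoxypropan-2-yl)-3,8-dimethyl-2-oxo-1,2,4,5,6,7,8,8a-octahydroazulen-6-yl propanoate | CCC(=O)O[C@@H]1C[C@H](C)[C@H]2CC(=O)C(C)=C2C[C@@H]1C(C)(C)OC(C)=O | target

## Step count and risks

Total steps: 9. Longest linear sequence: 9 steps (1 → 16); all other inputs are commercial.

The three steps most likely to fail:

Step 7 is the weakest. A seven-membered Stetter closure has little precedent, the aldehyde is masked as a lactol, and once the lactol opens the free C8 hydroxyl can add to the enone (5-exo oxa-Michael). The C1 configuration also rests on a modest thermodynamic preference, so some C1 epimer is to be expected. The fallback sets out from 12 and makes the same C1–C5 bond by a one-electron route. Tetrabutylammonium decatungstate (2 mol%), MeCN, 390 nm abstracts the hydridic hemiacetal C–H (or the formyl C–H of the open tautomer). The resulting nucleophilic α,α-dioxyalkyl (masked acyl) radical cyclises 7-exo onto the enone, and back hydrogen transfer gives the bridged hemiketal 1-[1-hydroxy-6-(2-hydroxypropan-2-yl)-3-methyl-8-oxabicyclo[3.2.1]octan-2-yl]butan-2-one F1 (stereocentres as in 13). Aqueous KOH opens it to the diketone 13, where the material comes back to the route, and the same base carries it on to 14.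

Step 4 is a photochemical radical chain. The risks are incomplete facial selectivity with a CH2-linked side chain and side reactions of the triplet sensitiser with the allylic C–H or vinyl group. The fallback sets out from 7 and generates the acetone ketyl reductively: acetone (3 equiv), SmI2 (2.2 equiv), t-BuOH, THF, −78 → 0 °C. The samarium ketyl adds to C7 anti to the side chain, and the tertiary samarium alkoxide is expected to translactonise, giving (4S)-4-[(1R,3S)-1-hydroxy-3-methylpent-4-en-1-yl]-5,5-dimethyldihydrofuran-2(3H)-one F2. DIBAL-H as in step 5 gives the lactol (4S)-4-[(1R,3S)-1-hydroxy-3-methylpent-4-en-1-yl]-5,5-dimethyltetrahydrofuran-2-ol F3. This is the ring-chain tautomer of 10 and equilibrates with it through the common hydroxy aldehyde, so the route is rejoined at 10.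

Step 9 acetylates a tertiary alcohol next to the C8 ester. Elimination to the isopropenyl compound or 1,3-migration of the propanoyl group could compete. The fallback sets out from 14 and reverses the order of the two acylations with a silyl relay. TESCl, imidazole, DMF, 0 °C gives (5S,6R,8S,8aR)-5-(2-hydroxypropan-2-yl)-3,8-dimethyl-6-[(triethylsilyl)oxy]-4,5,6,7,8,8a-hexahydroazulen-2(1H)-one F4. Ac2O, DMAP, Et3N, 50 °C (no Lewis acid, no ester that can migrate) gives 2-[(5S,6R,8S,8aR)-3,8-dimethyl-2-oxo-6-[(triethylsilyl)oxy]-1,2,4,5,6,7,8,8a-octahydroazulen-5-yl]propan-2-yl acetate F5. HF·pyridine, THF, 0 °C frees the secondary alcohol 2-[(5S,6R,8S,8aR)-6-hydroxy-3,8-dimethyl-2-oxo-1,2,4,5,6,7,8,8a-octahydroazulen-5-yl]propan-2-yl acetate F6. Propanoic anhydride, pyridine and DMAP then give the target directly, so the route is rejoined at 16.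

## Further compounds

F1 | step 7 | 1-[1-hydroxy-6-(2-hydroxypropan-2-yl)-3-methyl-8-oxabicyclo[3.2.1]octan-2-yl]butan-2-one (bridged hemiketal tautomer of 13) | O[C@]12C[C@H](C(C)(C)O)[C@H](O1)C[C@H](C)[C@H]2CC(=O)CC
F2 | step 4 | (4S)-4-[(1R,3S)-1-hydroxy-3-methylpent-4-en-1-yl]-5,5-dimethyldihydrofuran-2(3H)-one | O=C1C[C@@H]([C@H](O)C[C@H](C)C=C)C(C)(C)O1
F3 | step 4 | (4S)-4-[(1R,3S)-1-hydroxy-3-methylpent-4-en-1-yl]-5,5-dimethyltetrahydrofuran-2-ol | OC1C[C@@H]([C@H](O)C[C@H](C)C=C)C(C)(C)O1
F4 | step 9 | (5S,6R,8S,8aR)-5-(2-hydroxypropan-2-yl)-3,8-dimethyl-6-[(triethylsilyl)oxy]-4,5,6,7,8,8a-hexahydroazulen-2(1H)-one | CC[Si](CC)(CC)O[C@@H]1C[C@H](C)[C@H]2CC(=O)C(C)=C2C[C@@H]1C(C)(C)O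
F5 | step 9 | 2-[(5S,6R,8S,8aR)-3,8-dimethyl-2-oxo-6-[(triethylsilyl)oxy]-1,2,4,5,6,7,8,8a-octahydroazulen-5-yl]propan-2-yl acetate | CC[Si](CC)(CC)O[C@@H]1C[C@H](C)[C@H]2CC(=O)C(C)=C2C[C@@H]1C(C)(C)OC(C)=O
F6 | step 9 | 2-[(5S,6R,8S,8aR)-6-hydroxy-3,8-dimethyl-2-oxo-1,2,4,5,6,7,8,8a-octahydroazulen-5-yl]propan-2-yl acetate | O[C@@H]1C[C@H](C)[C@H]2CC(=O)C(C)=C2C[C@@H]1C(C)(C)OC(C)=O
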